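The runs were generated by integration for substances that don't exist, noise included.

In a one-step world, each equivalent of incoming ligand makes one equivalent of product. Here the starting complex takes ligand twice, passing through the complex with one exchanged, before it is the complex with two exchanged.

in all of them: starting complex 0.72 M
- south: incoming ligand 1 equiv; leaving ligand 0.25 equiv; temperature 75 °C; run made earlier
- south-east: incoming ligand 1 equiv; leaving ligand 0.39 equiv; temperature 90 °C; run made earlier
- north-east: incoming ligand 2.2 equiv; leaving ligand 0.50 equiv; temperature 75 °C; run made earlier
- eta: incoming ligand 1.00 equiv; leaving ligand 0.500 equiv; temperature 90 °C; time 6.0 d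
- gamma: incoming ligand 4.00 equiv; leaving ligand 0.340 equiv; temperature 90 °C; time 6.0 d

| south: time / d | south: complex with two exchanged / % | south-east: time / d | south-east: complex with two exchanged / % | north-east: time / d | north-east: complex with two exchanged / % |
|---|---|---|---|---|---|
| 0.833 | 5.2 | 0.833 | 18.8 | 1.67 | 41.4 |
| 2.00 | 15.2 | 1.67 | 27.5 | 4.00 | 69.8 |
| 4.00 | 25.5 | 2.50 | 31.4 | 5.00 | 74.9 |
| 6.00 | 28.5 | 3.00 | 32.1 | 6.00 | 78.9 |

(standard deviation of a reading: 1 percentage point)

- amounts and yields of complex with two exchanged count crystals too
- given per volume of solution although it is solid: crystals
- what may be going on: complex with two exchanged + incoming ligand -> leaving ligand + complex with three exchanged; complex with one exchanged + incoming ligand -> leaving ligand + complex with two exchanged; crystals <-> complex with two exchanged; starting complex + incoming ligand -> leaving ligand + complex with one exchanged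

- which one finishes higher in amount of complex with two exchanged, in percent of the starting complex charged ("neither" within 2 percentage points) (eta / gamma / neither)
- amount of complex with two exchanged at the end, in percent of the starting complex charged, eta
- amount of complex with two exchanged at the end, in percent of the starting complex charged, gamma

I first asked what each charge could pay for. I defined the cover, C, as the equivalents of incoming ligand charged, divided by the 2 that one finished complex needs. Gamma has C = 2.00, and eta has C = 0.500. C caps the yield, so eta's ceiling was 50.0%. With C below one, incoming ligand is eta's limiting reagent.

Next I asked where eta stops under that ceiling. The south-east run has the same C and temperature. It read 32.1% at 3.00 d, up 0.7 percentage points since the reading before. Its leaving ligand was lower, but the listed exchanges run one way. So I took about that reading for eta.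

Then I asked whether gamma had time to reach its ceiling, the whole charge. The south-east run at 0.833 d already read higher than the south run at 2.00 d. Those runs also differ in leaving ligand, but I put the gain on going from 75 °C to 90 °C and read a speed-up of about 2.40 times. Gamma also starts with 1.82 times the ligand of the north-east run. Dividing that run's time by both factors, I estimated that gamma would reach that run's last reading, 78.9%, in about 1.37 d, which is shorter than the 6.0 d allowed. That run was still rising, by 4 points in its last interval. So I expected gamma near its ceiling.

The forecast said gamma, with 33% for eta and 80% for gamma, lower than my ceiling, and warned that “the third-step rate is poorly constrained”.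

The flask gave 33.4% for eta and 98.2% for gamma, so gamma finished higher.

    complex with two exchanged + incoming ligand → leaving ligand + complex with three exchanged (k = 0.00310 /M/h, Ea = 109 kJ/mol)
    complex with one exchanged + incoming ligand → leaving ligand + complex with two exchanged (k = 0.102 /M/h, Ea = 76.0 kJ/mol)
    crystals ⇌ complex with two exchanged, rate k3*(cs3 - [complex with two exchanged]) while solid is left; crystals form when [complex with two exchanged] > cs3 (solubility = 12.0 mM, k = 0.828 /h)
    starting complex + incoming ligand → leaving ligand + complex with one exchanged (k = 0.0842 /M/h, Ea = 76.0 kJ/mol)
    (constants at 90 °C)

In gamma at 6.00 d, the complex with three exchanged stood at 1.81% of the starting complex charged. With C = 2.00, two exchanges on the whole charge take 50.0% of gamma's incoming ligand, the third exchange took 0.453% more, and 50% was left. A neighbour like eta with 0.600 equiv of incoming ligand has C = 0.300, a ceiling of 30.0%. It finished at 14.4%, with 54.5% of the starting complex still there.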